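**Plan**

- Retrosynthesis (labdane numbering): the C18 acetate, the free acid and C8=C17 are removed last (acetylation, saponification, Wittig). Ring A is then cut at C3–C4 by a retro-1,2-shift that puts C18 back into the ring between C3 and C4, so the 4α-formyl decalin is traced to a trans-fused homo-A cycloheptene oxide (4α,18α-epoxide).
- Further cuts: C4=C18 (ring-closing metathesis), the cyclobutane bond that masks the C5 isopropenyl group (fragmentation), C9–C11 (enolate alkylation) and C10–C1 (conjugate addition). These lead to (1R,5R)-verbenone, a five-carbon Grignard reagent and a six-carbon iodo ester.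
- Enabling feature: C4 of ring A is quaternary, carries the only oxidised one-carbon branch (C18) and has the CH2 carbon C3 as ring neighbour. A 1,2-shift of C3 from an oxygen-bearing ring carbon (C18) to a tertiary cation at C4 leaves exactly this pattern, with C18 expelled from a seven-membered ring as the aldehyde.
- Forward order: iodo ester; ring B is carried inside the pinane skeleton while C10 and the C9 chain are installed, then unveiled by strain-driven cyclobutane opening; the seven-membered homo-A ring is closed by metathesis and contracted to ring A; C18–OH, C8=CH2, acid and acetate follow.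
- Stereochemistry: C5 (verbenone bridgehead) and C13 (methyl hydrogen (R)-3-methylglutarate) are bought. C10 follows from cuprate attack anti to the CMe2 bridge, C9 from equilibration, and C4 from α-face epoxidation (anti to the C10 methyl) relayed by the stereospecific shift.

Key step: step 9

Remark: labdane numbering is used for all ring compounds (C18 = 4α-branch, C19 = 4β-methyl, C20 = 10β-methyl); (1R,5R)-(+)-verbenone, pent-4-en-1-ylmagnesium bromide (THF solution) and methyl hydrogen (R)-3-methylglutarate are taken to be purchasable.

**Route**

Step 1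
Reactants: 1 methyl hydrogen (R)-3-methylglutarate
Product: 3 (4S)-4-methyltetrahydro-2H-pyran-2-one, via hydroxy acid 2 (not isolated)
Conditions: LiBH4 (2.5 equiv), THF, 0 → 50 °C; then 3 M HCl, rt
Reagents that add atoms: none
Why: Chemoselective ester reduction then lactonisation: the acid is converted by the first equivalent of LiBH4 into its unreactive lithium carboxylate, the methyl ester is reduced to the primary alcohol and acidification closes the δ-lactone, so the ester terminus becomes the future C11 and the stereocentre (future C13) is not touched.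

Step 2
Reactants: 3 (4S)-4-methyltetrahydro-2H-pyran-2-one
Product: 4 methyl (3R)-5-iodo-3-methylpentanoate
Conditions: Me3SiI (2 equiv), MeOH (4 equiv), CH2Cl2, 0 °C → rt
Reagents that add atoms: iodotrimethylsilane C[Si](C)(C)I; methanol CO
Why: Silyl iodide-mediated lactone cleavage: the activated lactone is opened by iodide at the O–CH2 carbon (SN2) and the liberated carboxyl group is esterified by the methanol present, a standard route from lactones to ω-iodo esters that leaves the remote stereocentre unchanged (the descriptor changes to R only because iodine raises the priority of that branch).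

Step 3
Reactants: 5 (1R,5R)-(+)-verbenone; 6 pent-4-en-1-ylmagnesium bromide
Product: 7 (1R,4R,5R)-4,6,6-trimethyl-4-(pent-4-en-1-yl)bicyclo[3.1.1]heptan-2-one
Conditions: CuI (10 mol%), THF, −40 → 0 °C; then cold 1 M HCl
Reagents that add atoms: none
Why: Copper-catalysed conjugate addition of a Grignard reagent to a β,β-disubstituted enone: the organocopper species attacks C4 of verbenone from the face opposite the CMe2 bridge, which sets the quaternary centre (future C10) with the pentenyl chain anti to that bridge.

Step 4
Reactants: 7 (1R,4R,5R)-4,6,6-trimethyl-4-(pent-4-en-1-yl)bicyclo[3.1.1]heptan-2-one; 4 methyl (3R)-5-iodo-3-methylpentanoate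
Product: 8 methyl (3S)-3-methyl-5-[4,6,6-trimethyl-2-oxo-4-(pent-4-en-1-yl)bicyclo[3.1.1]hept-3-yl]pentanoate (side chain on C3 anti to the CMe2 bridge)
Conditions: LiN(iPr)2 (1.1 equiv), THF, −78 °C; then 4 (1.5 equiv), HMPA, −78 → 0 °C
Reagents that add atoms: none
Why: Lithium enolate alkylation (SN2): the ketone can enolise only towards C3 because the other α-carbon is a bridgehead, so the side chain is attached regiospecifically at the future C9, from the face opposite the CMe2 bridge, and this centre is equilibrated in step 6.

Step 5
Reactants: 8 alkylated bicyclic ketone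
Product: 9 methyl (3S)-5-[2-acetoxy-6-methyl-6-(pent-4-en-1-yl)-5-(prop-1-en-2-yl)cyclohex-2-en-1-yl]-3-methylpentanoate (isopropenyl trans to pentenyl; side chain cis to pentenyl)
Conditions: BF3·OEt2, Zn(OAc)2, Ac2O, 0 °C → rt
Reagents that add atoms: acetic anhydride CC(=O)OC(C)=O
Why: Lewis acid-promoted cyclobutane fragmentation (strain-release retro-aldol-type cleavage of the bond between the α-bridgehead and the CMe2 carbon): the tertiary cation loses a methyl proton to give the isopropenyl group while the enol is trapped as its acetate, so the other bridgehead becomes C5 with its configuration intact and the ring B cyclohexane is unveiled.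

Step 6
Reactants: 9 enol acetate
Product: 10 methyl (3S)-3-methyl-5-[2-methyl-6-oxo-2-(pent-4-en-1-yl)-3-(prop-1-en-2-yl)cyclohexyl]pentanoate (5α-H; 10β-CH3; 9α-H)
Conditions: K2CO3 (0.2 equiv), MeOH, rt
Reagents that add atoms: none
Why: Base-catalysed methanolysis (transesterification) of the enol acetate releases the C8 ketone, and the same base equilibrates C9 through the enolate to the more stable equatorial side chain (9α-H, trans to the pentenyl group); the minor epimer can be resubmitted.

Step 7
Reactants: 10 diene ketone
Product: 11 methyl (13S)-8-oxo-17-nor-A-homolabd-4(18)-en-15-oate (trans-fused cyclohexanone–cycloheptene; C18 is the ring carbon between C3 and C4)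
Conditions: (H2IMes)(PCy3)Cl2Ru=CHPh (second-generation Grubbs catalyst, 5 mol%), CH2Cl2 (5 mM), 40 °C
Reagents that add atoms: none
Why: Ring-closing olefin metathesis between the isopropenyl group on C5 and the terminal vinyl group of the chain on C10, which are held gauche on adjacent ring carbons, should close the trans-fused seven-membered ring with a trisubstituted C4=C18 double bond and expel ethene; no stereocentre is formed.

Step 8
Reactants: 11 homo-A alkene
Product: 12 methyl (13S)-4α,18α-epoxy-8-oxo-17-nor-A-homolabdan-15-oate
Conditions: mCPBA (1.1 equiv), NaHCO3, CH2Cl2, 0 °C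
Reagents that add atoms: 3-chloroperoxybenzoic acid OOC(=O)c1cccc(Cl)c1
Why: Prilezhaev epoxidation of the only C=C bond: the peracid should approach from the α-face, away from the axial C10 methyl group that hangs over the β-face of C4, to give the 4α,18α-epoxide, while Baeyer–Villiger oxidation of the ketone is much slower under these buffered conditions.

Step 9
Reactants: 12 4α,18α-epoxide
Product: 13 methyl (13S)-8,18-dioxo-17-norlabdan-15-oate (4α-CHO; 4β-CH3)
Conditions: B(C6F5)3 (5 mol%), toluene, −20 → 0 °C
Reagents that add atoms: none
Why: Meinwald (semipinacol) rearrangement: the Lewis acid binds the epoxide oxygen, the C4–O bond ionises at the tertiary carbon and the ring bond C18–C3 migrates to C4 anti to the departing oxygen while C18 becomes the aldehyde carbon, so the seven-membered ring contracts to ring A. The closest known reaction type is the Lewis acid-catalysed rearrangement of trisubstituted cycloalkene oxides to ring-contracted α-quaternary aldehydes (1-methylcyclohexene oxide to 1-methylcyclopentanecarbaldehyde is the textbook case). Ring A is closed not by a cyclisation but by a suprafacial 1,2-alkyl shift inside the existing ring (C3–C4 forms, C3–C18 breaks, seven to six). The new quaternary stereocentre C4 is set by inversion at C4, that is by the α-configuration of the epoxide, itself relayed from the C10 methyl group: C3 bonds to the face of C4 opposite the oxygen, which places the formyl group α (equatorial, C18) and the methyl group β (axial, C19). The step needs ionisation at C4 and not at C18 (secured by the tertiary against secondary cation), migration of the ring bond and not of the C18 hydride (secured by B(C6F5)3, a Lewis acid that favours alkyl shift in trisubstituted epoxides, and by the flexible seven-membered ring that lets C18–C3 align with the developing empty orbital), and tolerance of the ketone and the ester, which bind the catalyst only reversibly.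

Step 10
Reactants: 13 keto aldehyde
Product: 14 methyl (13S)-18-hydroxy-8-oxo-17-norlabdan-15-oate
Conditions: NaBH4 (0.5 equiv), EtOH–CH2Cl2, −78 °C
Reagents that add atoms: none
Why: Chemoselective borohydride reduction: at −78 °C with a sub-stoichiometric charge of NaBH4 an aldehyde reacts much faster than a ketone, so the neopentyl-type aldehyde should give the C18 alcohol while the α-branched C8 ketone and the ester remain.

Step 11
Reactants: 14 hydroxy ketone
Product: 15 methyl (13S)-18-hydroxylabd-8(17)-en-15-oate
Conditions: Ph3PCH3Br (4 equiv), KOC(CH3)3 (3.8 equiv), toluene, rt → 60 °C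
Reagents that add atoms: methyltriphenylphosphonium bromide C[P+](c1ccccc1)(c1ccccc1)c1ccccc1.[Br-]
Why: Wittig methylenation of the C8 ketone with excess methylidene ylide: the C18 hydroxyl only consumes one equivalent of ylide as its alkoxide, the ester is not attacked at this temperature, and C9 already holds its thermodynamic configuration, so no stereocentre is at risk.

Step 12
Reactants: 15 hydroxy ester
Product: 16 (13S)-18-hydroxylabd-8(17)-en-15-oic acid
Conditions: LiOH·H2O, THF–MeOH–H2O, rt; then 1 M HCl
Reagents that add atoms: lithium hydroxide [Li+].[OH-]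
Why: Saponification (BAc2 hydrolysis) of the unhindered methyl ester is carried out before the acetate is introduced, and hydroxide does not affect the 1,1-disubstituted alkene or any stereocentre.

Step 13
Reactants: 16 hydroxy acid
Product: 18 (13S)-18-acetoxylabd-8(17)-en-15-oic acid (target), via mixed anhydride 17 (not isolated)
Conditions: Ac2O (3 equiv), pyridine, DMAP (cat.), CH2Cl2, rt; then aq. NaHCO3–THF, rt; acidify to pH 3
Reagents that add atoms: acetic anhydride CC(=O)OC(C)=O
Why: DMAP-catalysed O-acetylation of the primary neopentyl-type alcohol: the carboxylic acid is acylated only as far as the mixed anhydride, which mild aqueous bicarbonate hydrolyses selectively back to the acid while the alkyl acetate survives.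

**Compound list**

1 | methyl hydrogen (R)-3-methylglutarate [(3R)-5-methoxy-3-methyl-5-oxopentanoic acid] | OC(=O)C[C@@H](C)CC(=O)OC | starting material
2 | (3S)-5-hydroxy-3-methylpentanoic acid | OC(=O)C[C@@H](C)CCO | intermediate (not isolated)
3 | (4S)-4-methyltetrahydro-2H-pyran-2-one | O=C1C[C@@H](C)CCO1 | intermediate
4 | methyl (3R)-5-iodo-3-methylpentanoate | ICC[C@H](C)CC(=O)OC | intermediate
5 | (1R,5R)-(+)-verbenone | O=C1C=C(C)[C@H]2C[C@@H]1C2(C)C | starting material
6 | pent-4-en-1-ylmagnesium bromide | C=CCCC[Mg]Br | starting material
7 | (1R,4R,5R)-4,6,6-trimethyl-4-(pent-4-en-1-yl)bicyclo[3.1.1]heptan-2-one (pentenyl anti to the CMe2 bridge) | O=C1C[C@@](C)(CCCC=C)[C@H]2C[C@@H]1C2(C)C | intermediate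
8 | methyl (3S)-3-methyl-5-[4,6,6-trimethyl-2-oxo-4-(pent-4-en-1-yl)bicyclo[3.1.1]hept-3-yl]pentanoate (C3 chain anti to the CMe2 bridge, cis to pentenyl) | O=C1[C@@H](CC[C@H](C)CC(=O)OC)[C@@](C)(CCCC=C)[C@H]2C[C@@H]1C2(C)C | intermediate
9 | methyl (3S)-5-[2-acetoxy-6-methyl-6-(pent-4-en-1-yl)-5-(prop-1-en-2-yl)cyclohex-2-en-1-yl]-3-methylpentanoate (isopropenyl trans to pentenyl; side chain cis to pentenyl) | CC(=O)OC1=CC[C@@H](C(C)=C)[C@](C)(CCCC=C)[C@@H]1CC[C@H](C)CC(=O)OC | intermediate
10 | methyl (3S)-3-methyl-5-[2-methyl-6-oxo-2-(pent-4-en-1-yl)-3-(prop-1-en-2-yl)cyclohexyl]pentanoate (5α-H, 10β-CH3, 9α-H) | O=C1CC[C@@H](C(C)=C)[C@](C)(CCCC=C)[C@H]1CC[C@H](C)CC(=O)OC | intermediate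
11 | methyl (13S)-8-oxo-17-nor-A-homolabd-4(18)-en-15-oate (trans-fused; 5α-H, 10β-CH3, 9β chain) | O=C1CC[C@H]2C(C)=CCCC[C@]2(C)[C@H]1CC[C@H](C)CC(=O)OC | intermediate
12 | methyl (13S)-4α,18α-epoxy-8-oxo-17-nor-A-homolabdan-15-oate | O=C1CC[C@H]2[C@]3(C)O[C@@H]3CCC[C@]2(C)[C@H]1CC[C@H](C)CC(=O)OC | intermediate
13 | methyl (13S)-8,18-dioxo-17-norlabdan-15-oate (4α-CHO, 4β-CH3) | O=C1CC[C@H]2[C@](C)(C=O)CCC[C@]2(C)[C@H]1CC[C@H](C)CC(=O)OC | intermediate
14 | methyl (13S)-18-hydroxy-8-oxo-17-norlabdan-15-oate | O=C1CC[C@H]2[C@](C)(CO)CCC[C@]2(C)[C@H]1CC[C@H](C)CC(=O)OC | intermediate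
15 | methyl (13S)-18-hydroxylabd-8(17)-en-15-oate | C=C1CC[C@H]2[C@](C)(CO)CCC[C@]2(C)[C@H]1CC[C@H](C)CC(=O)OC | intermediate
16 | (13S)-18-hydroxylabd-8(17)-en-15-oic acid | C=C1CC[C@H]2[C@](C)(CO)CCC[C@]2(C)[C@H]1CC[C@H](C)CC(=O)O | intermediate
17 | acetic (13S)-18-acetoxylabd-8(17)-en-15-oic anhydride | C=C1CC[C@H]2[C@](C)(COC(C)=O)CCC[C@]2(C)[C@H]1CC[C@H](C)CC(=O)OC(C)=O | intermediate (not isolated)
18 | (13S)-18-acetoxylabd-8(17)-en-15-oic acid (4α-CH2OAc, 4β-CH3, 5α-H, 9α-H, 10β-CH3) | C=C1CC[C@H]2[C@](C)(COC(C)=O)CCC[C@]2(C)[C@H]1CC[C@H](C)CC(=O)O | target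

**Step count**

Total: 13 steps. Longest linear sequence: 12 steps (steps 1, 2 and 4–13, from 1 to 18).

**Steps most likely to fail**

1. Step 4: slow SN2 attack of the neopentyl-type enolate carbon on an unactivated primary iodide, so that proton transfer, elimination of hydrogen iodide and attack of the enolate on the ester carbonyl compete. The fallback sets out from 4 and 7 and returns at 8. Iodide 4 would be oxidised (Kornblum oxidation; DMSO, NaHCO3, 110 °C) to methyl (3S)-3-methyl-5-oxopentanoate F1. The lithium enolate of 7 (LiN(iPr)2, THF, −78 °C) should add to this aldehyde far more readily than it is alkylated (aldol addition), giving the β-hydroxy ketone F2 as a mixture of diastereomers. Mesylation (MsCl, Et3N, CH2Cl2) to the mesylate F3, not isolated, and elimination with DBU should give the exocyclic enone F4. Conjugate reduction with [(Ph3P)CuH]6 and PhSiH3 in toluene, which spares the terminal alkene and the ester, would return 8 as a mixture of C9 epimers that converges in step 6.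

2. Step 9: migration of hydride from C18 in place of the ring bond, or erosion of stereospecificity through a long-lived cation at C4. The fallback sets out from 11 and returns at 13 by a halohydrin semipinacol ring contraction, in which no free cation is formed and the migrating bond is fixed by conformation.
   - NBS in THF–H2O at 0 °C should form the bromonium ion on the α-face; water opens it at the tertiary C4 from the β-face to give the bromohydrin F5.
   - K2CO3 in MeOH closes the 4β,18β-epoxide F6.
   - MgBr2·OEt2 (CH2Cl2, −20 °C) delivers bromide to C4 with inversion and gives the bromomagnesium alkoxide F7 of the 4α-bromo-18β-alcohol.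
   - On warming in toluene to 60 °C, the C18–C3 bond of the diequatorial conformer lies antiperiplanar to C4–Br and migrates as bromide leaves. C3 again bonds to C4 opposite an α-leaving group, so the same aldehyde 13 results.

3. Step 8: poor facial selectivity of the peracid on the flexible seven-membered ring, which would carry through to the C4 configuration. The fallback sets out from 11 and returns at 12 and replaces substrate control by reagent control: Shi epoxidation with the fructose-derived chiral ketone (the enantiomer whose spiro transition state places oxygen on the α-face of the trisubstituted alkene), KHSO5 (as 2KHSO5·KHSO4·K2SO4), K2CO3, MeCN–dimethoxymethane–H2O, 0 °C. This fallback makes no new compound (none F0).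

**Further compounds**

F1 | step 4 | methyl (3S)-3-methyl-5-oxopentanoate | O=CC[C@H](C)CC(=O)OC
F2 | step 4 | methyl (3S)-5-hydroxy-3-methyl-5-[4,6,6-trimethyl-2-oxo-4-(pent-4-en-1-yl)bicyclo[3.1.1]hept-3-yl]pentanoate (mixture at ring C3 and at the carbinol carbon) | O=C1C(C(O)C[C@H](C)CC(=O)OC)[C@@](C)(CCCC=C)[C@H]2C[C@@H]1C2(C)C
F3 | step 4 | methanesulfonate of F2 | O=C1C(C(OS(C)(=O)=O)C[C@H](C)CC(=O)OC)[C@@](C)(CCCC=C)[C@H]2C[C@@H]1C2(C)C
F4 | step 4 | methyl (3S)-3-methyl-5-[4,6,6-trimethyl-2-oxo-4-(pent-4-en-1-yl)bicyclo[3.1.1]hept-3-ylidene]pentanoate (alkene geometry immaterial) | O=C1C(=CC[C@H](C)CC(=O)OC)[C@@](C)(CCCC=C)[C@H]2C[C@@H]1C2(C)C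
F5 | step 9 | methyl (13S)-18α-bromo-4β-hydroxy-8-oxo-17-nor-A-homolabdan-15-oate | O=C1CC[C@H]2[C@@](C)(O)[C@H](Br)CCC[C@]2(C)[C@H]1CC[C@H](C)CC(=O)OC
F6 | step 9 | methyl (13S)-4β,18β-epoxy-8-oxo-17-nor-A-homolabdan-15-oate | O=C1CC[C@H]2[C@@]3(C)O[C@H]3CCC[C@]2(C)[C@H]1CC[C@H](C)CC(=O)OC
F7 | step 9 | bromomagnesium alkoxide of methyl (13S)-4α-bromo-18β-hydroxy-8-oxo-17-nor-A-homolabdan-15-oate | O=C1CC[C@H]2[C@](C)(Br)[C@@H](O[Mg]Br)CCC[C@]2(C)[C@H]1CC[C@H](C)CC(=O)OC
F0 | step 8 | none | none
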